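Ring C carries three contiguous substituents: C2-OCH3, the carboxyl carbon on C1, and C6-CH3. The route disconnects the C1-carbon bond and the C6-CH3 bond together, back to an aryl iodide in which C1-I lies between the C2 methoxy group and an unsubstituted C6-H. One palladium/norbornene (Catellani) operation with methyl tosylate and methyl acrylate methylates C6 and installs an acrylate at C1; the alkene is a masked carboxyl that is unveiled oxidatively only at the end. The precursor is the complete ring A-ring B-ring C depside, the 4-iodo-3-methoxyphenyl ester of the ring A-ring B acid, with all three phenols held as benzyl ethers so that the methylating agent finds no oxygen nucleophile.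

Key step: step 9

Remark: the target has no stereocentre; the E geometry of acrylate 15 is the only stereochemical element on the way and is destroyed in step 10. No structure needed correction, and the tribenzyl iodide 12 is kept as the key-step substrate because the benzyl ethers are inert to palladium and fall together in the last step.

Step 1
Reactants: 1 orsellinic acid (2,4-dihydroxy-6-methylbenzoic acid)
Product: 2 benzyl 2,4-bis(benzyloxy)-6-methylbenzoate
Conditions: BnBr (3.5 equiv), K2CO3, DMF, rt then 60 °C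
Reagents that add atoms: benzyl bromide, BrCc1ccccc1
Why: Williamson O-alkylation of the carboxylate and both phenols under carbonate in DMF, with excess bromide and gentle heating carrying the hydrogen-bonded 2-hydroxyl through as well.

Step 2
Reactants: 2 benzyl 2,4-bis(benzyloxy)-6-methylbenzoate
Product: 3 2,4-bis(benzyloxy)-6-methylbenzoic acid
Conditions: KOH, DMSO/H2O, 90 °C; then aq. HCl
Reagents that add atoms: potassium hydroxide, [K+].[OH-]
Why: Saponification of the hindered benzyl ester under forcing hydroxide conditions should free the acid while the aryl benzyl ethers, which hydroxide cannot cleave, stay in place.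

Step 3
Reactants: 1 orsellinic acid
Product: 4 allyl 2,4-dihydroxy-6-methylbenzoate
Conditions: allyl bromide (1.1 equiv), KHCO3, DMF, rt
Reagents that add atoms: allyl bromide, C=CCBr
Why: SN2 alkylation of the carboxylate only, since hydrogencarbonate deprotonates the carboxylic acid but not the phenols, and room temperature avoids decarboxylation.

Step 4
Reactants: 3 2,4-bis(benzyloxy)-6-methylbenzoic acid; 4 allyl 2,4-dihydroxy-6-methylbenzoate
Product: 6 allyl 4-{[2,4-bis(benzyloxy)-6-methylbenzoyl]oxy}-2-hydroxy-6-methylbenzoate, via 2,4-bis(benzyloxy)-6-methylbenzoyl chloride 5 (not isolated)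
Conditions: (COCl)2, cat. DMF, CH2Cl2, 0 °C to rt, evaporate; then 4, Et3N, cat. DMAP, CH2Cl2, 0 °C to rt
Reagents that add atoms: none
Why: Acid chloride formation followed by DMAP-catalysed O-acylation (classical depside coupling) should go only at the 4-hydroxyl, because the 2-hydroxyl is tied up in a hydrogen bond to the neighbouring ester carbonyl and is shielded by it.

Step 5
Reactants: 6 allyl 4-{[2,4-bis(benzyloxy)-6-methylbenzoyl]oxy}-2-hydroxy-6-methylbenzoate
Product: 7 allyl 2-(benzyloxy)-4-{[2,4-bis(benzyloxy)-6-methylbenzoyl]oxy}-6-methylbenzoate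
Conditions: BnBr, K2CO3, DMF, rt to 45 °C
Reagents that add atoms: benzyl bromide, BrCc1ccccc1
Why: Williamson etherification of the remaining chelated phenol, tolerated by the di-ortho-substituted depside ester and the allyl ester because anhydrous carbonate offers no competent acyl-transfer nucleophile.

Step 6
Reactants: 7 allyl 2-(benzyloxy)-4-{[2,4-bis(benzyloxy)-6-methylbenzoyl]oxy}-6-methylbenzoate
Product: 8 2-(benzyloxy)-4-{[2,4-bis(benzyloxy)-6-methylbenzoyl]oxy}-6-methylbenzoic acid
Conditions: Pd(PPh3)4 (5 mol%), morpholine, THF, rt; then dilute aq. HCl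
Reagents that add atoms: none
Why: Tsuji-Trost deallylation, in which zerovalent palladium ionises the allyl ester to a pi-allyl complex that morpholine captures, leaves benzyl ethers and the hindered aryl ester untouched and is placed before any aryl iodide exists.

Step 7
Reactants: 9 3-methoxyphenol
Product: 10 4-iodo-3-methoxyphenol
Conditions: NIS (1.0 equiv), MeCN, -20 °C to 0 °C, dark
Reagents that add atoms: N-iodosuccinimide, O=C1CCC(=O)N1I
Why: Electrophilic aromatic iodination of the free phenol under neutral conditions should favour the position para to the hydroxyl, the stronger donor, which is also ortho to the methoxy group; the minor ortho-to-hydroxyl isomer would be removed by chromatography.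

Step 8
Reactants: 8 2-(benzyloxy)-4-{[2,4-bis(benzyloxy)-6-methylbenzoyl]oxy}-6-methylbenzoic acid; 10 4-iodo-3-methoxyphenol
Product: 12 4-iodo-3-methoxyphenyl 2-(benzyloxy)-4-{[2,4-bis(benzyloxy)-6-methylbenzoyl]oxy}-6-methylbenzoate, via 2-(benzyloxy)-4-{[2,4-bis(benzyloxy)-6-methylbenzoyl]oxy}-6-methylbenzoyl chloride 11 (not isolated)
Conditions: (COCl)2, cat. DMF, CH2Cl2, 0 °C to rt, evaporate; then 10, Et3N, DMAP, CH2Cl2, 0 °C to rt
Reagents that add atoms: none
Why: Acid chloride/DMAP esterification of a phenol, the same depside coupling as in step 4, is compatible with the aryl iodide, the benzyl ethers and the existing hindered ester.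

Step 9
Reactants: 12 4-iodo-3-methoxyphenyl 2-(benzyloxy)-4-{[2,4-bis(benzyloxy)-6-methylbenzoyl]oxy}-6-methylbenzoate; 13 methyl 4-methylbenzenesulfonate (methyl tosylate); 14 methyl acrylate
Product: 15 methyl (2E)-3-{4-[(2-(benzyloxy)-4-{[2,4-bis(benzyloxy)-6-methylbenzoyl]oxy}-6-methylbenzoyl)oxy]-2-methoxy-6-methylphenyl}prop-2-enoate
Conditions: Pd(OAc)2 (10 mol%), tri(2-furyl)phosphine (22 mol%), norbornene (2 equiv), 13 (3 equiv), 14 (2 equiv), anhydrous K2CO3 (3 equiv), MeCN, 80 °C, argon
Reagents that add atoms: none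
Why: Catellani reaction: zerovalent palladium inserts into the C1-I bond of ring C, norbornene undergoes syn carbopalladation, and carbonate-assisted cleavage of the C6-H bond gives a five-membered aryl-norbornyl palladacycle, which adds methyl tosylate oxidatively to a tetravalent palladium species and reductively eliminates the C6-CH3 bond. With both ortho positions then occupied, steric pressure drives beta-carbon elimination of norbornene, and the C1 arylpalladium ends in a Heck reaction with methyl acrylate (syn insertion, syn beta-hydride elimination) to give the E-acrylate. The closest known reaction type is the palladium/norbornene ortho-methylation of ortho-substituted aryl iodides with methyl sulfonates and Heck termination. No ring is closed in the product and no stereocentre is formed; only the alkene geometry is set, by the Heck step. The step needs a single methylation at C6 and loss of norbornene before the Heck event: the C2 methoxy group blocks the second ortho site and supplies the ortho substituent that forces extrusion, while strained norbornene outcompetes the acrylate for the first arylpalladium. The three phenols are benzyl ethers, so methyl tosylate meets no oxygen nucleophile, and the di-ortho-substituted depside esters should resist anhydrous K2CO3.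

Step 10
Reactants: 15 methyl (2E)-3-aryl acrylate from step 9
Product: 17 4-formyl-3-methoxy-5-methylphenyl 2-(benzyloxy)-4-{[2,4-bis(benzyloxy)-6-methylbenzoyl]oxy}-6-methylbenzoate, via secondary ozonide (1,2,4-trioxolane) 16 (not isolated)
Conditions: O3, CH2Cl2, -78 °C, Sudan Red 7B as end-point indicator; then PPh3, -78 °C to rt
Reagents that add atoms: ozone, [O-][O+]=O
Why: Ozonolysis (Criegee mechanism) with reductive work-up cleaves the only alkene to the aryl aldehyde; the rings are deactivated by acyl and acyloxy groups, benzyl ethers react slowly at -78 °C, and the indicator dye stops ozone delivery at the end-point.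

Step 11
Reactants: 17 4-formyl-3-methoxy-5-methylphenyl 2-(benzyloxy)-4-{[2,4-bis(benzyloxy)-6-methylbenzoyl]oxy}-6-methylbenzoate
Product: 18 4-[(2-(benzyloxy)-4-{[2,4-bis(benzyloxy)-6-methylbenzoyl]oxy}-6-methylbenzoyl)oxy]-2-methoxy-6-methylbenzoic acid
Conditions: NaClO2, NaH2PO4, 2-methyl-2-butene, t-BuOH/THF/H2O, 0 °C to rt
Reagents that add atoms: sodium chlorite, [Na+].[O-]Cl=O
Why: Pinnick oxidation converts even a di-ortho-substituted aryl aldehyde to the acid under buffered conditions that leave esters and ethers alone, with 2-methyl-2-butene trapping hypochlorous acid before it can chlorinate the alkoxy-substituted rings.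

Step 12
Reactants: 18 4-[(2-(benzyloxy)-4-{[2,4-bis(benzyloxy)-6-methylbenzoyl]oxy}-6-methylbenzoyl)oxy]-2-methoxy-6-methylbenzoic acid
Product: 19 4-({4-[(2,4-dihydroxy-6-methylbenzoyl)oxy]-2-hydroxy-6-methylbenzoyl}oxy)-2-methoxy-6-methylbenzoic acid (target)
Conditions: H2 (1 atm), 10% Pd/C, EtOAc/THF, rt
Reagents that add atoms: none
Why: Catalytic hydrogenolysis removes the three aryl benzyl ethers in one operation under neutral, aprotic conditions at room temperature, which spare the two depside esters, the methyl ether and the decarboxylation-prone acid.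

Compound list
1 | orsellinic acid (2,4-dihydroxy-6-methylbenzoic acid) | Cc1cc(O)cc(O)c1C(=O)O | starting material
2 | benzyl 2,4-bis(benzyloxy)-6-methylbenzoate | Cc1cc(OCc2ccccc2)cc(OCc2ccccc2)c1C(=O)OCc1ccccc1 | intermediate
3 | 2,4-bis(benzyloxy)-6-methylbenzoic acid | Cc1cc(OCc2ccccc2)cc(OCc2ccccc2)c1C(=O)O | intermediate
4 | allyl 2,4-dihydroxy-6-methylbenzoate | Cc1cc(O)cc(O)c1C(=O)OCC=C | intermediate
5 | 2,4-bis(benzyloxy)-6-methylbenzoyl chloride | Cc1cc(OCc2ccccc2)cc(OCc2ccccc2)c1C(=O)Cl | intermediate
6 | allyl 4-{[2,4-bis(benzyloxy)-6-methylbenzoyl]oxy}-2-hydroxy-6-methylbenzoate | C=CCOC(=O)c1c(C)cc(OC(=O)c2c(C)cc(OCc3ccccc3)cc2OCc2ccccc2)cc1O | intermediate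
7 | allyl 2-(benzyloxy)-4-{[2,4-bis(benzyloxy)-6-methylbenzoyl]oxy}-6-methylbenzoate | C=CCOC(=O)c1c(C)cc(OC(=O)c2c(C)cc(OCc3ccccc3)cc2OCc2ccccc2)cc1OCc1ccccc1 | intermediate
8 | 2-(benzyloxy)-4-{[2,4-bis(benzyloxy)-6-methylbenzoyl]oxy}-6-methylbenzoic acid | OC(=O)c1c(C)cc(OC(=O)c2c(C)cc(OCc3ccccc3)cc2OCc2ccccc2)cc1OCc1ccccc1 | intermediate
9 | 3-methoxyphenol | COc1cccc(O)c1 | starting material
10 | 4-iodo-3-methoxyphenol | COc1cc(O)ccc1I | intermediate
11 | 2-(benzyloxy)-4-{[2,4-bis(benzyloxy)-6-methylbenzoyl]oxy}-6-methylbenzoyl chloride | ClC(=O)c1c(C)cc(OC(=O)c2c(C)cc(OCc3ccccc3)cc2OCc2ccccc2)cc1OCc1ccccc1 | intermediate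
12 | 4-iodo-3-methoxyphenyl 2-(benzyloxy)-4-{[2,4-bis(benzyloxy)-6-methylbenzoyl]oxy}-6-methylbenzoate | COc1cc(OC(=O)c2c(C)cc(OC(=O)c3c(C)cc(OCc4ccccc4)cc3OCc3ccccc3)cc2OCc2ccccc2)ccc1I | intermediate
13 | methyl 4-methylbenzenesulfonate (methyl tosylate) | COS(=O)(=O)c1ccc(C)cc1 | starting material
14 | methyl acrylate | C=CC(=O)OC | starting material
15 | methyl (2E)-3-{4-[(2-(benzyloxy)-4-{[2,4-bis(benzyloxy)-6-methylbenzoyl]oxy}-6-methylbenzoyl)oxy]-2-methoxy-6-methylphenyl}prop-2-enoate | COc1cc(OC(=O)c2c(C)cc(OC(=O)c3c(C)cc(OCc4ccccc4)cc3OCc3ccccc3)cc2OCc2ccccc2)cc(C)c1/C=C/C(=O)OC | intermediate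
16 | methyl 5-{4-[(2-(benzyloxy)-4-{[2,4-bis(benzyloxy)-6-methylbenzoyl]oxy}-6-methylbenzoyl)oxy]-2-methoxy-6-methylphenyl}-1,2,4-trioxolane-3-carboxylate (secondary ozonide, diastereomer mixture, configuration not controlled) | COc1cc(OC(=O)c2c(C)cc(OC(=O)c3c(C)cc(OCc4ccccc4)cc3OCc3ccccc3)cc2OCc2ccccc2)cc(C)c1C1OOC(O1)C(=O)OC | intermediate
17 | 4-formyl-3-methoxy-5-methylphenyl 2-(benzyloxy)-4-{[2,4-bis(benzyloxy)-6-methylbenzoyl]oxy}-6-methylbenzoate | COc1cc(OC(=O)c2c(C)cc(OC(=O)c3c(C)cc(OCc4ccccc4)cc3OCc3ccccc3)cc2OCc2ccccc2)cc(C)c1C=O | intermediate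
18 | 4-[(2-(benzyloxy)-4-{[2,4-bis(benzyloxy)-6-methylbenzoyl]oxy}-6-methylbenzoyl)oxy]-2-methoxy-6-methylbenzoic acid | COc1cc(OC(=O)c2c(C)cc(OC(=O)c3c(C)cc(OCc4ccccc4)cc3OCc3ccccc3)cc2OCc2ccccc2)cc(C)c1C(=O)O | intermediate
19 | 4-({4-[(2,4-dihydroxy-6-methylbenzoyl)oxy]-2-hydroxy-6-methylbenzoyl}oxy)-2-methoxy-6-methylbenzoic acid | COc1cc(OC(=O)c2c(C)cc(OC(=O)c3c(C)cc(O)cc3O)cc2O)cc(C)c1C(=O)O | target

Total step count: 12. Longest linear sequence: 10 steps (steps 1, 2, 4, 5, 6, 8, 9, 10, 11, 12).

Steps most likely to fail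

1. Step 9. The first arylpalladium may undergo a direct Heck reaction before norbornene inserts, the C1-I bond may be reduced, or the depside esters may be cleaved slowly by carbonate at 80 °C. The fallback gives up the C-H methylation and brings in ring C with its methyl and carboxyl groups already in place. It sets out from acid 8 (used as its chloride 11) and from orsellinic acid 1 and comes back to the route at target 19. Acid 1 is esterified at the carboxyl group only (BnBr, KHCO3, DMF, rt) to benzyl 2,4-dihydroxy-6-methylbenzoate F1. Chloride 11 then acylates the non-chelated 4-hydroxyl of F1 (Et3N, cat. DMAP, CH2Cl2) to give benzyl 4-[(2-(benzyloxy)-4-{[2,4-bis(benzyloxy)-6-methylbenzoyl]oxy}-6-methylbenzoyl)oxy]-2-hydroxy-6-methylbenzoate F2. O-Methylation of the remaining chelated hydroxyl (MeI, K2CO3, DMF) gives benzyl 4-[(2-(benzyloxy)-4-{[2,4-bis(benzyloxy)-6-methylbenzoyl]oxy}-6-methylbenzoyl)oxy]-2-methoxy-6-methylbenzoate F3. Hydrogenolysis of its four benzyl groups (H2, Pd/C, EtOAc) should give 19.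

2. Step 7. Iodination may occur in part ortho to the hydroxyl (para to the methoxy group) or twice, leaving a mixture that is hard to separate. The fallback fixes the regiochemistry through a nitrogen substituent and sets out from 9 and comes back at 10. Azo coupling of 9 with benzenediazonium tetrafluoroborate (aq. NaOH, 0 °C), which attacks para to the phenoxide, gives 3-methoxy-4-[(E)-phenyldiazenyl]phenol F4. Reductive cleavage with Na2S2O4 gives 4-amino-3-methoxyphenol F5. Diazotisation (NaNO2, aq. H2SO4, 0 °C) gives 4-hydroxy-2-methoxybenzenediazonium hydrogensulfate F6, which with KI should give 10 (Sandmeyer-type iodo-dediazoniation).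

3. Step 10. Ozone may over-oxidise the substrate at the benzylic C-H bonds of the ethers or at the alkoxy-substituted rings once the alkene is consumed, and the ozonide may be reduced incompletely. The fallback cleaves the alkene in two milder stages and sets out from 15 and comes back at 17. Osmium-catalysed syn-dihydroxylation (K2OsO2(OH)4 cat., NMO, citric acid, t-BuOH/THF/H2O, rt) gives racemic methyl (2S,3R)-3-{4-[(2-(benzyloxy)-4-{[2,4-bis(benzyloxy)-6-methylbenzoyl]oxy}-6-methylbenzoyl)oxy]-2-methoxy-6-methylphenyl}-2,3-dihydroxypropanoate F7. Glycol cleavage of F7 with NaIO4 (THF/H2O, rt) should give 17.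

Further compounds
F1 | step 9 | benzyl 2,4-dihydroxy-6-methylbenzoate | Cc1cc(O)cc(O)c1C(=O)OCc1ccccc1
F2 | step 9 | benzyl 4-[(2-(benzyloxy)-4-{[2,4-bis(benzyloxy)-6-methylbenzoyl]oxy}-6-methylbenzoyl)oxy]-2-hydroxy-6-methylbenzoate | Cc1cc(OC(=O)c2c(C)cc(OC(=O)c3c(C)cc(OCc4ccccc4)cc3OCc3ccccc3)cc2OCc2ccccc2)cc(O)c1C(=O)OCc1ccccc1
F3 | step 9 | benzyl 4-[(2-(benzyloxy)-4-{[2,4-bis(benzyloxy)-6-methylbenzoyl]oxy}-6-methylbenzoyl)oxy]-2-methoxy-6-methylbenzoate | COc1cc(OC(=O)c2c(C)cc(OC(=O)c3c(C)cc(OCc4ccccc4)cc3OCc3ccccc3)cc2OCc2ccccc2)cc(C)c1C(=O)OCc1ccccc1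
F4 | step 7 | 3-methoxy-4-[(E)-phenyldiazenyl]phenol | COc1cc(O)ccc1/N=N/c1ccccc1
F5 | step 7 | 4-amino-3-methoxyphenol | COc1cc(O)ccc1N
F6 | step 7 | 4-hydroxy-2-methoxybenzenediazonium hydrogensulfate | COc1cc(O)ccc1[N+]#N.OS(=O)(=O)[O-]
F7 | step 10 | racemic methyl (2S,3R)-3-{4-[(2-(benzyloxy)-4-{[2,4-bis(benzyloxy)-6-methylbenzoyl]oxy}-6-methylbenzoyl)oxy]-2-methoxy-6-methylphenyl}-2,3-dihydroxypropanoate (one enantiomer drawn) | COc1cc(OC(=O)c2c(C)cc(OC(=O)c3c(C)cc(OCc4ccccc4)cc3OCc3ccccc3)cc2OCc2ccccc2)cc(C)c1[C@@H](O)[C@H](O)C(=O)OC
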